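Numbers refer to the compound list after step 7. The target has no stereocentre, so no configuration has to be set. The side-chain hydroxyl is carried as a benzyl ether until the last step.

## Analysis of the target

Target 20 is a diaryl ether of two electron-rich benzene rings, with no other ring and no stereocentre. Ring A is a 2,6-dimethoxy-4-propylphenyl group bound to the ether oxygen through C1, so that oxygen sits between two methoxyls. Ring B carries the ether oxygen on C1, a free hydroxyl on C2, a methoxyl on C3 and a 3-hydroxypropyl chain on C5. It therefore has three contiguous oxygens of three different kinds. The sensitive groups are the guaiacol-type phenol, which oxidises easily, the two arenes, which are open to electrophiles, and the primary alcohol. The first difficulty is the C1(ring B)–O–C1(ring A) bond: neither ring is activated for nucleophilic aromatic substitution, and a doubly ortho-substituted phenol couples poorly under metal catalysis with an aryl halide that itself bears an ortho oxygen. The second is telling the three oxygens of ring B apart. The strategy rests on the adjacency C1–OAr, C2–OH, C3–OMe of ring B. These are the positions addressed by a 3-methoxybenzyne whose triple bond spans C1 and C2, with a nucleophile entering at C1 and an electrophile at C2. Ring A is available intact as phenol 12.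

## Retrosynthetic reasoning

20 from 19. The benzylic C–O bond of the side-chain ether is cut last. The primary alcohol stays masked through every organometallic step and is freed by hydrogenolysis, which leaves the diaryl ether, the methyl ethers and the phenol alone.

19 from 16. The C2–O bond of the ring B hydroxyl is traced back to a C2–I bond. This makes the C2 oxygen the one oxygen of ring B that arrives through a carbanion, which distinguishes it from its two neighbours without any selective protection. Forward, the iodide of 16 has to be exchanged for lithium, borylated and oxidised while the benzyl ether stays intact.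

16 from 11 and 12. Both bonds on the adjacent carbons C1 and C2 of ring B are cut together: C1–O to the ring A oxygen and C2–I. This leads to aryne 14, released from silyl triflate 11, to phenoxide 13 made from phenol 12, and to a perfluoroalkyl iodide as iodine donor. The cut is placed here because the hindered ether bond then forms at a strained, sterically open carbon without a metal catalyst, ring A enters as a bought compound, and C2 is functionalised in the same event. The forward reaction must add the phenoxide at C1 and not C2, and the aryl anion 15 must take iodine and not a proton.

11 from 9. The triflate S–O bond is cut. The triflate comes from the carbamate by way of phenoxide 10, so the group that directed the metalation is exchanged for the leaving group of the aryne precursor in one flask.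

9 from 5. The C2–Si bond is cut because C2 is the only ring position lying between two oxygen directing groups. Directed ortho-metalation of 5, passing through 6, 7 and 8, should place silicon there and nowhere else.

5 from 4. The carbamoyl C–O bond is cut; an isocyanate adds to the phenol.

4 from 1 and 2. The aryl–CH2 bond is cut. Hydroboration of alkene 1 gives borane 3, which is coupled with bromophenol 2. The coupling is run on the free phenol, before the carbamate is installed, because an aryl N-monoalkyl carbamate would fragment by E1cB in the aqueous base of a B-alkyl Suzuki–Miyaura coupling.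

## Alternatives that were turned down

Alternative 1: Ring A is built from an open chain and aromatised late. The disconnection cuts a ring A C–C bond next to the aryloxy carbon, leading to keto ester A2. A2 would come from O-alkylation of the ring B phenol A3 with an α-halo ketone. In the forward key step an alkoxide base forms the enolate of A2 at the aryloxy-bearing carbon. This enolate attacks the methyl ester in a Claisen (Dieckmann-type) closure and gives the cyclohexane-1,3-dione A1. Dehydrogenation to the resorcinol level, double O-methylation and hydrogenolysis would follow.
- For: the ether C–O bond is made by a simple SN2 reaction, so no hindered aryl–oxygen coupling is needed. On this point the alternative is stronger than the aryne step. The symmetric 1,3-dione also fixes the ring A pattern automatically, and the closure is textbook carbanion chemistry.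
- Against: ring A is built in many operations although it can be bought complete as 12. The dehydrogenation of a 2-aryloxy-1,3-dione needs halogenation–elimination or hot palladium conditions, which threaten the electron-rich ring B and the benzyl ethers. The route also needs A3, in which the three oxygens of ring B are already differentiated, so the central problem of the target is only moved into a separate synthesis.
- Comparison: the chosen strategy risks one less-charted step but solves the ring B pattern and the ether bond together, and it is far shorter.

Alternative 2: Ring B is built from a pyranone. The disconnection cuts two ring B bonds, C1–C6 and C2–C3. This leads to the silyl ketene acetal A5, made from the aryloxyacetic acid obtained by alkylating 12 with a haloacetate, and to methyl 3-bromocoumalate A6. In the forward key step A5 adds across C3 and C6 of A6. Decarboxylation and loss of a silanol then aromatise the adduct to A4, which carries the aryloxy group, the free C2 hydroxyl and a C3 bromide.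
- For: the polarity of the two partners dictates the regiochemistry, and the ether oxygen is again attached by SN2. The product has the C2 hydroxyl already free and distinct from the C3 position. On predictability of the oxygen pattern this route is at least as good as the aryne route.
- Against: A4 carries an ester where the target has a three-carbon chain, so reduction and a two-carbon homologation are needed. The bromide must be exchanged for methoxide next to a phenol that first has to be protected. A5 is a very electron-rich, moisture-sensitive reagent that may add to A6 in a stepwise conjugate fashion and open the pyranone instead of cycloadding.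
- Comparison: the chosen route brings in the chain and the methoxyl with the starting material and needs only three steps after its key step, where this one needs about twice as many.

Alternative 3: Ring A is built from a four-membered ring. The disconnection leads to the 4-chlorocyclobutenone A8, made from a squarate diester and phenol A3, and to alkenylstannane A9. In the forward key step palladium-catalysed Stille coupling joins the chlorine-bearing carbon of A8 to the tin-bearing carbon of A9. The 4-alkenylcyclobutenone opens thermally to a dienylketene, and six-electron electrocyclisation and tautomerisation give phenol A7. O-methylation and hydrogenolysis would follow.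
- For: the ether bond comes from addition–elimination on the squarate, the cascade is convergent and reliable, and the ring A regiochemistry is built in. On the ease of the C–O bond it is stronger than the aryne step.
- Against: it needs A3 again. It needs a site-selective reduction of an unsymmetrical squarate to reach A8, which is a sensitive intermediate, and it uses stoichiometric tin. It also differentiates the two ring A oxygens, which the target does not require, at the cost of an extra methylation.
- Comparison: the chosen route buys ring A and places its single risk in one step on readily made partners.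

Key step: step 5

## Route

Step 1
Reactants: 1 allyl benzyl ether; 2 3-bromo-5-methoxyphenol
Product: 4 3-[3-(benzyloxy)propyl]-5-methoxyphenol, via alkyl-9-BBN 3 (not isolated)
Conditions: 1, 9-BBN, THF, 0 °C to rt; then 2, Pd(OAc)2 (3 mol%), SPhos (6 mol%), 3 M aq K3PO4, THF, 60 °C
Reagents that add atoms: none
Why: 9-BBN adds anti-Markovnikov to the terminal alkene, and the hydroxide-activated borane 3 transmetalates to the arylpalladium bromide in a B-alkyl Suzuki–Miyaura coupling, the bulky biaryl phosphine favouring reductive elimination over β-hydride elimination. The phenol is carried as its phenoxide, which is why the coupling precedes carbamoylation.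

Step 2
Reactants: 4 3-[3-(benzyloxy)propyl]-5-methoxyphenol
Product: 5 3-[3-(benzyloxy)propyl]-5-methoxyphenyl N-(propan-2-yl)carbamate
Conditions: i-PrNCO, Et3N (cat.), CH2Cl2, rt
Reagents that add atoms: isopropyl isocyanate, CC(C)N=C=O
Why: Amine-catalysed addition of the phenol O–H across the isocyanate (carbamoylation) gives the N-monoalkyl carbamate, a strong metalation director that can later be removed under mild base; the benzyl ether and the arene are inert.

Step 3
Reactants: 5 3-[3-(benzyloxy)propyl]-5-methoxyphenyl N-(propan-2-yl)carbamate
Product: 9 5-[3-(benzyloxy)propyl]-3-methoxy-2-(trimethylsilyl)phenyl N-(propan-2-yl)carbamate, via N-silyl carbamate 6 (not isolated), via aryllithium 7 (not isolated), via bis-silyl carbamate 8 (not isolated)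
Conditions: TMSOTf, TMEDA, Et2O, 0 °C to rt; n-BuLi, TMEDA, −78 °C; TMSCl, −78 °C to rt; aq NaHSO4
Reagents that add atoms: chlorotrimethylsilane, C[Si](C)(C)Cl
Why: Directed ortho-metalation: after N-silylation in the flask masks the N–H, n-BuLi/TMEDA removes the ring proton between the carbamate oxygen and the methoxyl, the site activated by both groups, and TMSCl silylates aryllithium 7; aqueous acid strips the N-silyl group of 8. At −78 °C this metalation should outrun deprotonation of the benzylic ether CH2 and anionic Fries migration.

Step 4
Reactants: 9 5-[3-(benzyloxy)propyl]-3-methoxy-2-(trimethylsilyl)phenyl N-(propan-2-yl)carbamate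
Product: 11 5-[3-(benzyloxy)propyl]-3-methoxy-2-(trimethylsilyl)phenyl trifluoromethanesulfonate, via silylphenol 10 (not isolated)
Conditions: DBU, Et2NH, MeCN, 40 °C; then PhNTf2, rt
Reagents that add atoms: N-phenylbis(trifluoromethanesulfonimide), O=S(=O)(N(c1ccccc1)S(=O)(=O)C(F)(F)F)C(F)(F)F
Why: DBU deprotonates the carbamate N–H and the anion expels the phenoxide (E1cB), with Et2NH trapping the isocyanate as a urea; the phenoxide of 10 is then O-sulfonylated by PhNTf2, a triflating agent mild enough to leave the aryl–silicon bond intact.

Step 5
Reactants: 11 5-[3-(benzyloxy)propyl]-3-methoxy-2-(trimethylsilyl)phenyl trifluoromethanesulfonate; 12 2,6-dimethoxy-4-propylphenol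
Product: 16 5-[3-(benzyloxy)propyl]-1-(2,6-dimethoxy-4-propylphenoxy)-2-iodo-3-methoxybenzene, via potassium phenoxide 13 (not isolated), via aryne 14 (not isolated), via arylpotassium 15 (not isolated)
Conditions: 12, KH, THF, 0 °C; then KF, 18-crown-6, C4F9I, 0 °C, dark; 11 in THF added slowly, 0 °C to rt
Reagents that add atoms: nonafluorobutyl iodide, FC(F)(F)C(F)(F)C(F)(F)C(F)(F)I
Why: Fluoride from KF/18-crown-6 attacks the silicon of 11 and the resulting aryl anion expels triflate, releasing aryne 14 at low stationary concentration. Phenoxide 13, made beforehand with KH so that no O–H acid is left, adds to the strained triple bond; the attacked carbon has only a hydrogen-bearing neighbour on its open side, so the two ortho methoxyls of ring A should be tolerated far better than in a metal-mediated aryl ether coupling. The C3 methoxyl withdraws electron density through the sigma framework and distorts the aryne so that C1 is the flatter, more electrophilic end, and attack at C1 leaves the charge at C2 in an in-plane orbital next to two C–O bonds (arylpotassium 15). Anion 15 then attacks the iodine of C4F9I (halogen-philic substitution), and the expelled perfluorobutyl anion collapses to the perfluoroalkene and fluoride, which makes the iodine transfer irreversible. The closest known reaction types are the three-component aryne couplings in which a thiolate or an amine adds and the aryl anion is halogenated by a polyfluorinated organic halide, together with fluoride-induced O-arylation of phenols by silylaryl triflates; the hindered phenoxide is the less explored partner. No ring is closed and no stereocentre is created. The step needs site selectivity of addition (secured by the C3 methoxyl), iodination and not protonation of 15 (secured by the aprotic medium, THF in place of acetonitrile, and excess C4F9I), and phenoxide and not fluoride as nucleophile (secured by the soluble crown-complexed phenoxide); exclusion of light and slow addition of 11 are meant to suppress electron transfer from 13 to C4F9I and attack of 15 on a second aryne.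

Step 6
Reactants: 16 5-[3-(benzyloxy)propyl]-1-(2,6-dimethoxy-4-propylphenoxy)-2-iodo-3-methoxybenzene
Product: 19 4-[3-(benzyloxy)propyl]-2-(2,6-dimethoxy-4-propylphenoxy)-6-methoxyphenol, via aryllithium 17 (not isolated), via lithium arylborate 18 (not isolated)
Conditions: n-BuLi, THF, −78 °C; B(OMe)3, −78 to 0 °C; then 30% aq H2O2, aq NaOH, 0 °C; aq Na2S2O3
Reagents that add atoms: hydrogen peroxide, OO
Why: Iodine–lithium exchange at −78 °C is faster than any deprotonation and gives the C2 aryllithium 17, stabilised by its two flanking oxygens; borylation to 18 and peroxide-induced 1,2-migration of the aryl group from boron to oxygen (exchange–borylation–oxidation) deliver the phenol.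

Step 7
Reactants: 19 4-[3-(benzyloxy)propyl]-2-(2,6-dimethoxy-4-propylphenoxy)-6-methoxyphenol
Product: 20 2-(2,6-dimethoxy-4-propylphenoxy)-4-(3-hydroxypropyl)-6-methoxyphenol
Conditions: H2 (1 atm), 10% Pd/C, EtOAc/EtOH, rt
Reagents that add atoms: none
Why: Hydrogenolysis of the benzyl ether over palladium on carbon frees the primary alcohol; the diaryl ether, the methyl ethers and the arene rings are not reduced at ambient pressure and temperature.

## Compound list

1 | allyl benzyl ether, [(prop-2-en-1-yloxy)methyl]benzene | C=CCOCc1ccccc1 | starting material
2 | 3-bromo-5-methoxyphenol | COc1cc(O)cc(Br)c1 | starting material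
3 | 9-[3-(benzyloxy)propyl]-9-borabicyclo[3.3.1]nonane | C(CCOCc1ccccc1)B1C2CCCC1CCC2 | intermediate (not isolated)
4 | 3-[3-(benzyloxy)propyl]-5-methoxyphenol | COc1cc(O)cc(CCCOCc2ccccc2)c1 | intermediate
5 | 3-[3-(benzyloxy)propyl]-5-methoxyphenyl N-(propan-2-yl)carbamate | CC(C)NC(=O)Oc1cc(OC)cc(CCCOCc2ccccc2)c1 | intermediate
6 | 3-[3-(benzyloxy)propyl]-5-methoxyphenyl N-(propan-2-yl)-N-(trimethylsilyl)carbamate | CC(C)N([Si](C)(C)C)C(=O)Oc1cc(OC)cc(CCCOCc2ccccc2)c1 | intermediate (not isolated)
7 | {4-[3-(benzyloxy)propyl]-2-methoxy-6-{[(propan-2-yl)(trimethylsilyl)carbamoyl]oxy}phenyl}lithium | CC(C)N([Si](C)(C)C)C(=O)Oc1cc(CCCOCc2ccccc2)cc(OC)c1[Li] | intermediate (not isolated)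
8 | 5-[3-(benzyloxy)propyl]-3-methoxy-2-(trimethylsilyl)phenyl N-(propan-2-yl)-N-(trimethylsilyl)carbamate | CC(C)N([Si](C)(C)C)C(=O)Oc1cc(CCCOCc2ccccc2)cc(OC)c1[Si](C)(C)C | intermediate (not isolated)
9 | 5-[3-(benzyloxy)propyl]-3-methoxy-2-(trimethylsilyl)phenyl N-(propan-2-yl)carbamate | CC(C)NC(=O)Oc1cc(CCCOCc2ccccc2)cc(OC)c1[Si](C)(C)C | intermediate
10 | 5-[3-(benzyloxy)propyl]-3-methoxy-2-(trimethylsilyl)phenol (present in the flask as its amidinium phenoxide) | COc1cc(CCCOCc2ccccc2)cc(O)c1[Si](C)(C)C | intermediate (not isolated)
11 | 5-[3-(benzyloxy)propyl]-3-methoxy-2-(trimethylsilyl)phenyl trifluoromethanesulfonate | COc1cc(CCCOCc2ccccc2)cc(OS(=O)(=O)C(F)(F)F)c1[Si](C)(C)C | intermediate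
12 | 2,6-dimethoxy-4-propylphenol | CCCc1cc(OC)c(O)c(OC)c1 | starting material
13 | potassium 2,6-dimethoxy-4-propylphenoxide | CCCc1cc(OC)c([O-])c(OC)c1.[K+] | intermediate (not isolated)
14 | 5-[3-(benzyloxy)propyl]-3-methoxy-1,2-didehydrobenzene (aryne) | COC1=CC(CCCOCc2ccccc2)=CC#C1 | intermediate (not isolated)
15 | {4-[3-(benzyloxy)propyl]-2-(2,6-dimethoxy-4-propylphenoxy)-6-methoxyphenyl}potassium | CCCc1cc(OC)c(Oc2cc(CCCOCc3ccccc3)cc(OC)c2[K])c(OC)c1 | intermediate (not isolated)
16 | 5-[3-(benzyloxy)propyl]-1-(2,6-dimethoxy-4-propylphenoxy)-2-iodo-3-methoxybenzene | CCCc1cc(OC)c(Oc2cc(CCCOCc3ccccc3)cc(OC)c2I)c(OC)c1 | intermediate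
17 | {4-[3-(benzyloxy)propyl]-2-(2,6-dimethoxy-4-propylphenoxy)-6-methoxyphenyl}lithium | CCCc1cc(OC)c(Oc2cc(CCCOCc3ccccc3)cc(OC)c2[Li])c(OC)c1 | intermediate (not isolated)
18 | lithium {4-[3-(benzyloxy)propyl]-2-(2,6-dimethoxy-4-propylphenoxy)-6-methoxyphenyl}trimethoxyborate | [Li+].CCCc1cc(OC)c(Oc2cc(CCCOCc3ccccc3)cc(OC)c2[B-](OC)(OC)OC)c(OC)c1 | intermediate (not isolated)
19 | 4-[3-(benzyloxy)propyl]-2-(2,6-dimethoxy-4-propylphenoxy)-6-methoxyphenol | CCCc1cc(OC)c(Oc2cc(CCCOCc3ccccc3)cc(OC)c2O)c(OC)c1 | intermediate
20 | 2-(2,6-dimethoxy-4-propylphenoxy)-4-(3-hydroxypropyl)-6-methoxyphenol | CCCc1cc(OC)c(Oc2cc(CCCO)cc(OC)c2O)c(OC)c1 | target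

## Step count and least certain steps

Total step count: 7. Longest linear sequence: 7 steps, from 1 and 2 to 20; phenol 12 enters at step 5.

Step 5 (key step). Three things are most likely to go wrong.
- Anion 15 may be protonated before iodine transfer, by traces of phenol 12 or moisture, which would give the iodine-free ether.
- The very electron-rich phenoxide 13 may transfer an electron to C4F9I, which would lead to radical chemistry of the phenoxide.
- The aryne may be captured by fluoride or by 15 instead of by the hindered phenoxide.

Fallback: the three-component event is given up and the two bonds are made one after the other. It sets out from 11 and 12. Fluoride-induced O-arylation with proton capture (CsF, MeCN, rt) has the same site selectivity and should give 5-[3-(benzyloxy)propyl]-1-(2,6-dimethoxy-4-propylphenoxy)-3-methoxybenzene F1. Directed metalation of F1 with s-BuLi/TMEDA in THF at −78 °C removes the C2 proton between the methoxyl and the aryloxy group. This rejoins the route at aryllithium 17, which is borylated and oxidised as in step 6 to give 19 without passing through iodide 16.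

Step 1. Oxidative addition into the electron-rich bromophenoxide may be slow, so that protodeboronation or β-hydride elimination of the alkyl group competes. Fallback: the bond is made by a base-free Negishi coupling on the carbamate. It sets out from 2, which is carbamoylated (i-PrNCO, Et3N, CH2Cl2) to 3-bromo-5-methoxyphenyl N-(propan-2-yl)carbamate F2. The commercial 3-(benzyloxy)propyl bromide is converted with Zn and LiCl in THF into [3-(benzyloxy)propyl]zinc bromide F3. F2 and F3 are coupled with Pd(OAc)2/SPhos in THF at rt to 50 °C. The alkylzinc halide is not basic enough to fragment the N–H carbamate, and the fallback comes back to the route at 5.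

Step 6. Aryllithium 17 may be protonated or butylated before borylation, borylation at the crowded carbon may be incomplete, and alkaline peroxide may over-oxidise the electron-rich phenol. Fallback: a palladium-catalysed C–O coupling in place of the organolithium and peroxide sequence. It sets out from 16, which is hydroxylated with KOH under Pd2(dba)3/tBuXPhos in 1,4-dioxane/H2O at 100 °C, and comes back to the route at 19 with no new intermediate.

## Further compounds

F1 | step 5 | 5-[3-(benzyloxy)propyl]-1-(2,6-dimethoxy-4-propylphenoxy)-3-methoxybenzene | CCCc1cc(OC)c(Oc2cc(CCCOCc3ccccc3)cc(OC)c2)c(OC)c1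
F2 | step 1 | 3-bromo-5-methoxyphenyl N-(propan-2-yl)carbamate | CC(C)NC(=O)Oc1cc(OC)cc(Br)c1
F3 | step 1 | [3-(benzyloxy)propyl]zinc bromide | Br[Zn]CCCOCc1ccccc1
F0 | step 6 | none | none
A1 | alternative 1 | 2-{2-(benzyloxy)-5-[3-(benzyloxy)propyl]-3-methoxyphenoxy}-5-propylcyclohexane-1,3-dione | CCCC1CC(=O)C(Oc2cc(CCCOCc3ccccc3)cc(OC)c2OCc2ccccc2)C(=O)C1
A2 | alternative 1 | methyl 6-{2-(benzyloxy)-5-[3-(benzyloxy)propyl]-3-methoxyphenoxy}-5-oxo-3-propylhexanoate | CCCC(CC(=O)OC)CC(=O)COc1cc(CCCOCc2ccccc2)cc(OC)c1OCc1ccccc1
A3 | alternative 1 | 2-(benzyloxy)-5-[3-(benzyloxy)propyl]-3-methoxyphenol | COc1cc(CCCOCc2ccccc2)cc(O)c1OCc1ccccc1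
A4 | alternative 2 | methyl 3-bromo-5-(2,6-dimethoxy-4-propylphenoxy)-4-hydroxybenzoate | CCCc1cc(OC)c(Oc2cc(C(=O)OC)cc(Br)c2O)c(OC)c1
A5 | alternative 2 | 2-{[2,2-bis(trimethylsilyloxy)ethenyl]oxy}-1,3-dimethoxy-5-propylbenzene | CCCc1cc(OC)c(OC=C(O[Si](C)(C)C)O[Si](C)(C)C)c(OC)c1
A6 | alternative 2 | methyl 3-bromo-2-oxo-2H-pyran-5-carboxylate | COC(=O)C1=COC(=O)C(Br)=C1
A7 | alternative 3 | 2-{2-(benzyloxy)-5-[3-(benzyloxy)propyl]-3-methoxyphenoxy}-3-methoxy-5-propylphenol | CCCc1cc(O)c(Oc2cc(CCCOCc3ccccc3)cc(OC)c2OCc2ccccc2)c(OC)c1
A8 | alternative 3 | 2-{2-(benzyloxy)-5-[3-(benzyloxy)propyl]-3-methoxyphenoxy}-4-chloro-3-methoxycyclobut-2-en-1-one | COC1=C(Oc2cc(CCCOCc3ccccc3)cc(OC)c2OCc2ccccc2)C(=O)C1Cl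
A9 | alternative 3 | tributyl(pent-1-en-2-yl)stannane | CCCC(=C)[Sn](CCCC)(CCCC)CCCC
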